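Minutes per factor of ten is the unit I reckon in, so that a fade becomes a subtraction of decades.

| setting | east | larch | maple | birch |
|---|---|---|---|---|
| substrate | 0.20 M | 0.20 M | 0.20 M | 0.20 M |
| first nucleophile | 1.6 M | 0.800 M | 0.800 M | 0.800 M |
| gas | 14 mM (held) | 14 mM (held) | 14 mM (held) | 14 mM (held) |
| temperature | 50 °C |  | 50 °C | 25 °C |
| remark | run made earlier | at 50 °C until 25 min, from then on at 25 °C |  |  |
| time |  | 50 min | 50 min | 50 min |

east run (percent of the substrate charged)

| time / min | target / % | substrate / % |
|---|---|---|
| 0.667 | 22 | 42 |
| 1.33 | 33 | 18 |
| 2.00 | 36 | 8 |
| 3.00 | 39 | 1 |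
| 4.00 | 38 | 0 |
| 5.00 | 35 | 0 |

(each reading ± 1.5 percentage points)

- the flask that comes out highest in amount of target, in percent of the substrate charged, or "all alike" when all lie within 1.5 percentage points (larch / maple / birch / all alike)
- target at the end, in percent of the substrate charged, larch
- target at the end, in percent of the substrate charged, maple
- target at the end, in percent of the substrate charged, birch

- the earlier runs were read with a standard deviation of 1.5 percentage points
- at the start none of the gas is in solution
- the earlier runs do not show what temperature does; that part of a forecast is a guess

In east the substrate stands at 8 % at 2.00 min, so it loses a decade in 1.82 min. What I want is the decade time of the target, and east offers two ways to it.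

Tail way, from the target's fall between 3.00 min and 5.00 min:

  42.6 min per decade

Peak way: at the peak, making equals fading. With the fade slow, the substrate fraction at the peak of east, read at 3.00 min, is about the substrate's decade time over the target's, so the target's decade time is about the substrate's times ten to the power of peak time over substrate decade time:

  80.6 min per decade

They part by a factor 1.89. The tail way cheats: it hangs on a drop of 4 percentage points between two readings, each with a scatter of 1.5 points. The peak way is coarse too, for its peak time is a scattered reading, but it draws on the substrate's fall and not on that small drop, so I commit to 80.6 min as the fade decade time, the minutes in which the target falls by a factor of ten. With the gas held, I take the fade as pseudo-first-order and the same at lower c(first nucleophile).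

The selectivity at the peak of east reads 39.4 %. I assume the side path needs no first nucleophile, so the odds of capture scale with c(first nucleophile). Going from 1.6 M to 0.800 M gives 24.5 %. Maple then loses 0.621 decades:

  24.5 % falls to 5.88 % (the tail way gives 1.64 %)

East shows nothing of temperature, so I put no number on larch or birch.

The forecast says “Over 50 minutes, the slow loss of target dominates.” It names birch, with larch 11 %, maple 5 % and birch 25 %. Its maple lies 0.88 points below mine.

The flask that comes out highest is birch at 33.1 %, with larch at 12.9 % and maple at 7.64 %.

    substrate → intermediate (k = 0.0630 min⁻¹, Ea = 98.0 kJ mol⁻¹)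
    first nucleophile + intermediate → target (k = 1.70 L mol⁻¹ min⁻¹, Ea = 41.0 kJ mol⁻¹)
    second nucleophile + intermediate → other capture product (k = 9.40 L mol⁻¹ min⁻¹, Ea = 52.0 kJ mol⁻¹)
    intermediate → solvolysis product (k = 1.70 min⁻¹, Ea = 69.0 kJ mol⁻¹)
    intermediate → side product (k = 0.0110 min⁻¹, Ea = 92.0 kJ mol⁻¹)
    second nucleophile + target → over-reaction product (k = 0.460 L mol⁻¹ min⁻¹, Ea = 55.0 kJ mol⁻¹)
    gas ⇌ second nucleophile, rate k7*(csat - [second nucleophile]) (kL = 0.180 min⁻¹)
    (constants at 25 °C)

Birch stands 8.1 points above the forecast. Maple falls from 14.9 % at 25.0 min to 7.64 % at 50.0 min, a decade time of 86.4 min against the 80.6 min I reckoned. Larch, cold after 25 min, goes from 14.9 % to 12.9 % over the same stretch, a decade time of 405 min, which is 5.02 times 80.6 min. At that pace, larch read at 2.0 h comes to 8.67 %, and that neighbouring flask holds 8.42 %.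

Readings and results were computed with made-up constants.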